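**Retrosynthetic overview**
- Numbering follows 1,5,10-triazabicyclo[11.4.0]heptadec-15-en-11-one (N1, N5, N10, C11=O, C13, C15=C16, C17). Ring A is the tetrahydropyridine (N1, C13–C17), ring C is the 13-membered lactam, and ring B is a temporary 1,3-oxazinan-2-one.
- Enabling feature: in ring A the C15=C16 alkene lies opposite the N1–C13 bond, so N1–C17 and C13–C14 are the two bonds of an imino Diels–Alder retron. The side-chain ketone oxygen stands 1,3 to N1 (N1–C17–CH2–C=O), so at the alcohol level it can be tied to N1 through one carbonyl carbon.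
- Key disconnection: intramolecular [4+2] of a carbamate-tethered (E)-N-acylimine with an (E)-1-substituted butadiene. Rings A and B form together, and C13 and C17 are both set from one carbinol centre, which the late oxidation to the ketone erases.
- In the key step C13 carries Me3Si–C≡C–. This group has no α-hydrogen, so no enecarbamate tautomer can form, and it is a latent CH2CO2H (hydroboration–oxidation).
- Afterwards: amide formation with a Boc/acetal-masked C4–N–C3 chain, opening of ring B by hydroxide, closure of ring C last at N1–C2 by reductive amination, then oxidation and Boc removal.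

Key step: step 6

Assumption: the (S,S)-cobalt salen catalyst leaves the (S)-epoxide, and the 1,3-induction in step 6 follows the outward-pentyl model given there. If the induction runs the other way, the (R,R)-catalyst in step 1 corrects the whole series.

Step 1
Reactants: 1 rac-1,2-epoxyheptane
Product: 2 (S)-1,2-epoxyheptane
Conditions: (S,S)-[N,N'-bis(3,5-di-tert-butylsalicylidene)-1,2-cyclohexanediaminato]Co(OAc) (0.5 mol %, trivalent cobalt), H2O (0.55 equiv), neat, 0 → 23 °C; distillation
Reagents that add atoms: none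
Why: Hydrolytic kinetic resolution, in which the chiral cobalt complex hydrolyses the (R)-epoxide much faster, so that (S)-2 is left and distilled off; this is the only stereocentre taken from an external chiral source.

Step 2
Reactants: 2 (S)-1,2-epoxyheptane
Product: 3 (S)-non-1-yn-4-ol
Conditions: LiC≡CH·H2NCH2CH2NH2, DMSO, 0 → 23 °C; H2O
Reagents that add atoms: lithium acetylide–ethylenediamine complex, [Li+].[C-]#C.NCCN
Why: SN2 opening of a terminal epoxide by acetylide at the unsubstituted carbon, which leaves the C–O stereocentre untouched.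

Step 3
Reactants: 3 (S)-non-1-yn-4-ol
Product: 5 (S,E)-undeca-1,3-dien-6-ol, via alkenylzirconocene 4 (not isolated)
Conditions: Cp2Zr(H)Cl (2.2 equiv), THF, 23 °C, dark; then CH2=CHBr (1 M in THF), Pd(PPh3)4 (5 mol %, zerovalent palladium), 23 → 40 °C; H2O
Reagents that add atoms: vinyl bromide, C=CBr
Why: The first equivalent of hydride is consumed by the hydroxyl group, syn-hydrozirconation then places zirconium on the terminal carbon, and Negishi-type cross-coupling with vinyl bromide proceeds with retention to give the (E)-diene.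

Step 4
Reactants: 5 (S,E)-undeca-1,3-dien-6-ol
Product: 7 (S,E)-undeca-1,3-dien-6-yl carbamate, via N-trichloroacetyl carbamate 6 (not isolated)
Conditions: Cl3CC(O)NCO, CH2Cl2, 0 °C; then K2CO3 (0.2 equiv), MeOH, 0 → 23 °C
Reagents that add atoms: trichloroacetyl isocyanate, O=C=NC(=O)C(Cl)(Cl)Cl
Why: Addition of the alcohol to the acyl isocyanate followed by methanolysis of the trichloroacetyl group is a mild carbamoylation that does not touch the C–O bond, so the configuration is kept.

Step 5
Reactants: 7 (S,E)-undeca-1,3-dien-6-yl carbamate; 8 3-(trimethylsilyl)prop-2-ynal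
Product: 9 (S,E)-undeca-1,3-dien-6-yl N-[1-(phenylsulfonyl)-3-(trimethylsilyl)prop-2-yn-1-yl]carbamate (both epimers at the sulfone carbon)
Conditions: PhSO2Na (2 equiv), HCO2H, THF–H2O 1:2, 23 °C
Reagents that add atoms: sodium benzenesulfinate, [Na+].[O-]S(=O)c1ccccc1
Why: Three-component α-amidoalkylation (carbamate, aldehyde, sulfinate) gives a storable α-amido sulfone; its new centre forms unselectively, which is irrelevant because it becomes trigonal in step 6.

Step 6
Reactants: 9 α-amido sulfone
Product: 11 (3S,4aS,8R)-3-pentyl-8-[(trimethylsilyl)ethynyl]-4,4a,7,8-tetrahydro-3H-pyrido[1,2-c][1,3]oxazin-1-one, via N-acylimine 10 (not isolated)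
Conditions: Cs2CO3 (3 equiv), 4 Å MS, BHT (cat.), toluene (0.01 M), 23 °C, then 110 °C
Reagents that add atoms: none
Why: Cs2CO3 expels benzenesulfinate from 9 (E1cB) and the neutral (E)-N-acylimine 10 then enters a concerted but asynchronous intramolecular imino Diels–Alder reaction of normal electron demand, the closest known reaction type being the thermal cycloaddition of carbamate-tethered N-acylimines to 1,3-dienes. Ring A closes by the [4+2] event itself, the imine carbon bonding to the unsubstituted diene terminus (C8–C7) and the nitrogen to the substituted terminus (N–C4a), an orientation asked for both by the frontier coefficients and by the tether, while ring B closes as the fused six-membered ring of a type 1 intramolecular cycloaddition through that same N–C4a bond. C4a is controlled by the carbinol centre C3: carbamate resonance holds the four-atom tether in a boat-like fold in which the pentyl group takes the outward (bowsprit) position, so that only one diene face is reached and H3 and H4a come out syn. C8 is controlled by the (E) geometry of the acylimine together with the endo position of the carbamate carbonyl under the diene, which puts the alkynyl group exo and hence trans to C4 across the nitrogen, the arrangement that also avoids A(1,3) strain between the alkynyl group and the carbamate C=O. The step needs chemoselectivity for C=N, and the substrate secures it because the alkynyl carbon carries no hydrogen (no tautomerisation to an enecarbamate) and because addition to the C≡C bond would have to close an eight-membered ring. Any leakage in facial or endo/exo selectivity gives diastereomers of 11 that can be separated before the carbinol centre is erased, so the enantiopurity of the target rests on that of 2.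

Step 7
Reactants: 11 cycloadduct
Product: 14 2-[(3S,4aS,8R)-1-oxo-3-pentyl-4,4a,7,8-tetrahydro-3H-pyrido[1,2-c][1,3]oxazin-8-yl]acetic acid, via vinylborane 12 (not isolated), via acylsilane 13 (not isolated)
Conditions: Cy2BH (1.3 equiv, made in the flask from BH3·SMe2 and cyclohexene), THF, 0 → 23 °C; then 3 M NaOH, 30% H2O2, 0 → 40 °C; acidify to pH 3
Reagents that add atoms: hydrogen peroxide, OO
Why: Hydroboration–oxidation of a 1-silylalkyne, in which the bulky borane adds to the alkyne far faster than to the ring alkene and places boron on the silicon-bearing carbon, and alkaline peroxide then oxidises the C–B bond and cleaves the acylsilane to the acid without touching C8.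

Step 8
Reactants: 15 3,3-diethoxypropan-1-amine (3 equiv); 16 4-bromobutanenitrile
Product: 18 tert-butyl (3-cyanopropyl)(3,3-diethoxypropyl)carbamate, via secondary amine 17 (not isolated)
Conditions: K2CO3, MeCN, 50 °C; excess 15 removed in vacuo; then Boc2O, CH2Cl2, 23 °C
Reagents that add atoms: di-tert-butyl dicarbonate, CC(C)(C)OC(=O)OC(=O)OC(C)(C)C
Why: SN2 monoalkylation of an excess of the primary amine, followed by carbamate protection of the secondary amine formed.

Step 9
Reactants: 18 Boc nitrile
Product: 19 tert-butyl (4-aminobutyl)(3,3-diethoxypropyl)carbamate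
Conditions: H2 (4 bar), Raney Ni, NH3 in MeOH, 23 °C
Reagents that add atoms: none
Why: Catalytic hydrogenation of the nitrile in the presence of ammonia gives the primary amine and leaves the Boc group and the acetal intact.

Step 10
Reactants: 14 acid; 19 amine
Product: 20 tert-butyl (3,3-diethoxypropyl)[4-({[(3S,4aS,8R)-1-oxo-3-pentyl-4,4a,7,8-tetrahydro-3H-pyrido[1,2-c][1,3]oxazin-8-yl]acetyl}amino)butyl]carbamate
Conditions: DCC, HOBt, CH2Cl2, 0 → 23 °C
Reagents that add atoms: none
Why: Carbodiimide amide coupling of an unhindered primary amine with a β-(acylamino) acid whose stereocentre is not α to the carboxyl group and so cannot racemise.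

Step 11
Reactants: 20 amide
Product: 21 tert-butyl (3,3-diethoxypropyl){4-[({(2R,6S)-6-[(2S)-2-hydroxyheptyl]-1,2,3,6-tetrahydropyridin-2-yl}acetyl)amino]butyl}carbamate
Conditions: KOH (20 equiv), EtOH–H2O 4:1, 90 °C (sealed tube)
Reagents that add atoms: none
Why: Basic hydrolysis of the six-membered cyclic carbamate (acyl–oxygen cleavage, then loss of carbonate) removes ring B, while the tert-butyl carbamate, the acetal and the secondary amide resist hydroxide.

Step 12
Reactants: 21 amino alcohol
Product: 24 tert-butyl (13R,17S)-17-[(2S)-2-hydroxyheptyl]-11-oxo-1,5,10-triazabicyclo[11.4.0]heptadec-15-ene-5-carboxylate, via amino aldehyde 22 (not isolated), via cyclic iminium ion 23 (not isolated)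
Conditions: AcOH–H2O 4:1, 40 °C; concentrate (toluene azeotrope); then slow addition to NaBH(OAc)3 (5 equiv), ClCH2CH2Cl (final 1 mM), 23 °C
Reagents that add atoms: none
Why: Aqueous acetic acid unmasks the aldehyde without loss of Boc, and at high dilution the ring nitrogen condenses reversibly with the unhindered aldehyde to the 13-membered iminium ion, which NaBH(OAc)3 reduces irreversibly (intramolecular reductive amination) without touching any stereocentre.

Step 13
Reactants: 24 macrocyclic alcohol
Product: 25 tert-butyl (13R,17S)-11-oxo-17-(2-oxoheptyl)-1,5,10-triazabicyclo[11.4.0]heptadec-15-ene-5-carboxylate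
Conditions: Dess–Martin periodinane (1.5 equiv), CH2Cl2, 0 → 23 °C; aq Na2S2O3/NaHCO3
Reagents that add atoms: none
Why: Dess–Martin oxidation turns the secondary alcohol into the ketone under mildly acidic conditions that keep N1 protonated and so disfavour retro-Michael epimerisation at C17; the auxiliary carbinol centre is erased here.

Step 14
Reactants: 25 Boc ketone
Product: 26 (13R,17S)-17-(2-oxoheptyl)-1,5,10-triazabicyclo[11.4.0]heptadec-15-en-11-one
Conditions: CF3CO2H–CH2Cl2 1:4, 0 °C; cold aq K2CO3, extraction
Reagents that add atoms: none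
Why: Acidolysis of the tert-butyl carbamate frees N5 at low temperature, conditions under which the alkene, the lactam and the β-amino ketone should stay unchanged.

**Compound list**
1 | rac-1,2-epoxyheptane | CCCCCC1CO1 | starting material
2 | (S)-1,2-epoxyheptane | CCCCC[C@H]1CO1 | intermediate
3 | (S)-non-1-yn-4-ol | C#CC[C@@H](O)CCCCC | intermediate
4 | (S,E)-alkenylzirconocene chloride, oxygen bound as zirconocene chloride alkoxide | CCCCC[C@@H](C/C=C/[Zr](Cl)(C1C=CC=C1)C1C=CC=C1)O[Zr](Cl)(C1C=CC=C1)C1C=CC=C1 | intermediate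
5 | (S,E)-undeca-1,3-dien-6-ol | C=C/C=C/C[C@@H](O)CCCCC | intermediate
6 | (S,E)-undeca-1,3-dien-6-yl N-(trichloroacetyl)carbamate | C=C/C=C/C[C@@H](OC(=O)NC(=O)C(Cl)(Cl)Cl)CCCCC | intermediate
7 | (S,E)-undeca-1,3-dien-6-yl carbamate | C=C/C=C/C[C@@H](OC(N)=O)CCCCC | intermediate
8 | 3-(trimethylsilyl)prop-2-ynal | C[Si](C)(C)C#CC=O | starting material
9 | (S,E)-undeca-1,3-dien-6-yl N-[1-(phenylsulfonyl)-3-(trimethylsilyl)prop-2-yn-1-yl]carbamate, both epimers at the sulfone carbon | C=C/C=C/C[C@@H](OC(=O)NC(C#C[Si](C)(C)C)S(=O)(=O)c1ccccc1)CCCCC | intermediate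
10 | (S,E)-undeca-1,3-dien-6-yl (E)-N-[3-(trimethylsilyl)prop-2-yn-1-ylidene]carbamate | C=C/C=C/C[C@@H](OC(=O)/N=C/C#C[Si](C)(C)C)CCCCC | intermediate
11 | (3S,4aS,8R)-3-pentyl-8-[(trimethylsilyl)ethynyl]-4,4a,7,8-tetrahydro-3H-pyrido[1,2-c][1,3]oxazin-1-one | O=C1O[C@@H](CCCCC)C[C@H]2C=CC[C@H](C#C[Si](C)(C)C)N12 | intermediate
12 | 8-[(Z)-2-(dicyclohexylboryl)-2-(trimethylsilyl)vinyl] analogue of 11 | O=C1O[C@@H](CCCCC)C[C@H]2C=CC[C@H](/C=C(\[Si](C)(C)C)B(C3CCCCC3)C3CCCCC3)N12 | intermediate
13 | 8-[2-oxo-2-(trimethylsilyl)ethyl] analogue of 11 (acylsilane) | O=C1O[C@@H](CCCCC)C[C@H]2C=CC[C@H](CC(=O)[Si](C)(C)C)N12 | intermediate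
14 | 2-[(3S,4aS,8R)-1-oxo-3-pentyl-4,4a,7,8-tetrahydro-3H-pyrido[1,2-c][1,3]oxazin-8-yl]acetic acid | O=C1O[C@@H](CCCCC)C[C@H]2C=CC[C@H](CC(=O)O)N12 | intermediate
15 | 3,3-diethoxypropan-1-amine | CCOC(CCN)OCC | starting material
16 | 4-bromobutanenitrile | N#CCCCBr | starting material
17 | 4-[(3,3-diethoxypropyl)amino]butanenitrile | CCOC(CCNCCCC#N)OCC | intermediate
18 | tert-butyl (3-cyanopropyl)(3,3-diethoxypropyl)carbamate | CCOC(CCN(CCCC#N)C(=O)OC(C)(C)C)OCC | intermediate
19 | tert-butyl (4-aminobutyl)(3,3-diethoxypropyl)carbamate | CCOC(CCN(CCCCN)C(=O)OC(C)(C)C)OCC | intermediate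
20 | amide of 14 with 19 | O=C1O[C@@H](CCCCC)C[C@H]2C=CC[C@H](CC(=O)NCCCCN(CCC(OCC)OCC)C(=O)OC(C)(C)C)N12 | intermediate
21 | (2R,6S)-tetrahydropyridine amino alcohol with (2S)-2-hydroxyheptyl group, acetal and Boc | CCCCC[C@H](O)C[C@H]1C=CC[C@H](CC(=O)NCCCCN(CCC(OCC)OCC)C(=O)OC(C)(C)C)N1 | intermediate
22 | amino aldehyde from 21 | CCCCC[C@H](O)C[C@H]1C=CC[C@H](CC(=O)NCCCCN(CCC=O)C(=O)OC(C)(C)C)N1 | intermediate
23 | 13-membered cyclic iminium ion (N1=C2) | CCCCC[C@H](O)C[C@H]1C=CC[C@@H]2CC(=O)NCCCCN(C(=O)OC(C)(C)C)CCC=[N+]21 | intermediate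
24 | tert-butyl (13R,17S)-17-[(2S)-2-hydroxyheptyl]-11-oxo-1,5,10-triazabicyclo[11.4.0]heptadec-15-ene-5-carboxylate | CCCCC[C@H](O)C[C@H]1C=CC[C@@H]2CC(=O)NCCCCN(C(=O)OC(C)(C)C)CCCN21 | intermediate
25 | tert-butyl (13R,17S)-11-oxo-17-(2-oxoheptyl)-1,5,10-triazabicyclo[11.4.0]heptadec-15-ene-5-carboxylate | CCCCCC(=O)C[C@H]1C=CC[C@@H]2CC(=O)NCCCCN(C(=O)OC(C)(C)C)CCCN21 | intermediate
26 | (13R,17S)-17-(2-oxoheptyl)-1,5,10-triazabicyclo[11.4.0]heptadec-15-en-11-one | CCCCCC(=O)C[C@H]1C=CC[C@@H]2CC(=O)NCCCCNCCCN21 | target

**Step count**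
Total steps: 14. Longest linear sequence: 12 (steps 1–7 and 10–14); steps 8 and 9 build the side fragment.

**Steps most likely to fail**

1. Step 6.
   - What may go wrong: the alkynyl acylimine may be lost to oligomerisation, hydrolysis or re-addition of sulfinate before the tether folds into the cisoid carbamate conformer that the cycloaddition needs. E/Z leakage at the slim alkynyl imine may also erode the trans selectivity.
   - Fallback: it sets out from carbamate 7 and comes back at acid 14. It uses a more electrophilic, firmly (E)-configured glyoxylate acylimine and brings in the missing carbon afterwards. Carbamate 7 is condensed with methyl glyoxylate to the hydroxy adduct F1, which Ac2O/pyridine turns into the acetate F2. Thermolysis in o-dichlorobenzene at 180 °C expels acetic acid to give the glyoxylate N-acylimine F3, which cyclises through the same endo-carbonyl fold to the bicyclic ester F4. LiOH gives the bicyclic acid F5. Isobutyl chloroformate/N-methylmorpholine gives the mixed anhydride F6, and diazomethane gives the diazoketone F7. Wolff rearrangement (Ag(O2CPh), Et3N, THF–H2O) passes through the ketene F8, with retention at the migrating carbon, to 14 (Arndt–Eistert homologation).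

2. Step 12.
   - What may go wrong: intermolecular condensation may outrun ring closure, because iminium formation at the doubly α-branched nitrogen is slow. The aldehyde may also lose its carbamate nitrogen by β-elimination.
   - Fallback: it sets out from acid 14 and amine 19 and comes back at 24. The hindered N–C bond is made intermolecularly and the ring is closed at the amide instead. Amine 19 is treated with allyl chloroformate to give the Alloc acetal F9, and aqueous acetic acid frees the Alloc aldehyde F10. Acid 14 is hydrolysed with KOH to the amino hydroxy acid F11. Reductive amination of F11 with an excess of F10 (NaBH(OAc)3) gives the N-alkylated acid F12. Pd(PPh3)4/morpholine removes the Alloc group to give the seco amino acid F13. Macrolactamisation at high dilution (diphenylphosphoryl azide, NaHCO3, DMF, 0 °C) then closes ring C to 24.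

3. Step 7.
   - What may go wrong: competing hydroboration of the ring alkene, or stalling of the oxidation at the acylsilane stage.
   - Fallback: it sets out from 11 and comes back at 14, replacing the borane by metal-vinylidene chemistry. K2CO3/MeOH removes silicon to give the terminal alkyne F14. Anti-Markovnikov hydration with CpRuCl(Ph2PCH2PPh2) (5 mol %, i-PrOH–H2O, 100 °C) gives the aldehyde F15. Pinnick oxidation (NaClO2, NaH2PO4, 2-methyl-2-butene) then gives 14.

**Further compounds**
F1 | step 6 | methyl 2-hydroxy-2-[({[(S,E)-undeca-1,3-dien-6-yl]oxy}carbonyl)amino]acetate | C=C/C=C/C[C@@H](OC(=O)NC(O)C(=O)OC)CCCCC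
F2 | step 6 | methyl 2-acetoxy-2-[({[(S,E)-undeca-1,3-dien-6-yl]oxy}carbonyl)amino]acetate | C=C/C=C/C[C@@H](OC(=O)NC(OC(C)=O)C(=O)OC)CCCCC
F3 | step 6 | methyl (E)-2-[({[(S,E)-undeca-1,3-dien-6-yl]oxy}carbonyl)imino]acetate | C=C/C=C/C[C@@H](OC(=O)/N=C/C(=O)OC)CCCCC
F4 | step 6 | methyl (3S,4aS,8R)-1-oxo-3-pentyl-4,4a,7,8-tetrahydro-3H-pyrido[1,2-c][1,3]oxazine-8-carboxylate | O=C1O[C@@H](CCCCC)C[C@H]2C=CC[C@H](C(=O)OC)N12
F5 | step 6 | (3S,4aS,8R)-1-oxo-3-pentyl-4,4a,7,8-tetrahydro-3H-pyrido[1,2-c][1,3]oxazine-8-carboxylic acid | O=C1O[C@@H](CCCCC)C[C@H]2C=CC[C@H](C(=O)O)N12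
F6 | step 6 | isobutyl carbonic mixed anhydride of F5 | O=C1O[C@@H](CCCCC)C[C@H]2C=CC[C@H](C(=O)OC(=O)OCC(C)C)N12
F7 | step 6 | (3S,4aS,8R)-8-(diazoacetyl)-3-pentyl-4,4a,7,8-tetrahydro-3H-pyrido[1,2-c][1,3]oxazin-1-one | O=C1O[C@@H](CCCCC)C[C@H]2C=CC[C@H](C(=O)C=[N+]=[N-])N12
F8 | step 6 | ketene from F7 | O=C1O[C@@H](CCCCC)C[C@H]2C=CC[C@H](C=C=O)N12
F9 | step 12 | tert-butyl (4-{[(allyloxy)carbonyl]amino}butyl)(3,3-diethoxypropyl)carbamate | CCOC(CCN(CCCCNC(=O)OCC=C)C(=O)OC(C)(C)C)OCC
F10 | step 12 | tert-butyl (4-{[(allyloxy)carbonyl]amino}butyl)(3-oxopropyl)carbamate | O=CCCN(CCCCNC(=O)OCC=C)C(=O)OC(C)(C)C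
F11 | step 12 | 2-{(2R,6S)-6-[(2S)-2-hydroxyheptyl]-1,2,3,6-tetrahydropyridin-2-yl}acetic acid | CCCCC[C@H](O)C[C@H]1C=CC[C@H](CC(=O)O)N1
F12 | step 12 | N-alkylated acid from F11 and F10 | CCCCC[C@H](O)C[C@H]1C=CC[C@H](CC(=O)O)N1CCCN(CCCCNC(=O)OCC=C)C(=O)OC(C)(C)C
F13 | step 12 | seco amino acid | CCCCC[C@H](O)C[C@H]1C=CC[C@H](CC(=O)O)N1CCCN(CCCCN)C(=O)OC(C)(C)C
F14 | step 7 | (3S,4aS,8R)-8-ethynyl-3-pentyl-4,4a,7,8-tetrahydro-3H-pyrido[1,2-c][1,3]oxazin-1-one | O=C1O[C@@H](CCCCC)C[C@H]2C=CC[C@H](C#C)N12
F15 | step 7 | 2-[(3S,4aS,8R)-1-oxo-3-pentyl-4,4a,7,8-tetrahydro-3H-pyrido[1,2-c][1,3]oxazin-8-yl]acetaldehyde | O=C1O[C@@H](CCCCC)C[C@H]2C=CC[C@H](CC=O)N12
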